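**Retrosynthetic overview** (briarane numbering C1–C20 is used throughout)
1. Last disconnections: C6–Cl (SN2 on the 6R allylic alcohol) and C5–C6 (Nozaki–Hiyama–Kishi closure of the ten-membered ring from a C5 alkenyl iodide and a C6 aldehyde).
2. Key disconnection: the cyclohexane ring C1–C14–C13–C12–C11–C10 is opened by a Diels–Alder transform across C13–C14 and C1–C10, giving 2-silyloxy diene 31 (C6–C13, C17–C20, butanolide in place) and cyclic β-silyl enal 10 (C1–C5, C14–C16).
3. Enabling feature: in that ring O12 is para to C1 and C20 sits on C11 (a C11=C12 silyl enol ether retron); C15 on C1 and C9 on C10 are cis across the new C1–C10 bond, while C2 and O14 are cis on the other face. C15 is therefore raised to a formyl group (endo activator, later reduced to CH3), and C2–O and C14 are tied into a 2,5-dihydro-1,2-oxasilole whose silicon is the latent O14.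
4. Ring order: butanolide (step 16), temporary oxasilole (step 5), cyclohexene (step 22), spiro-epoxide (step 28), ten-membered ring (step 32).
5. Stereocentres: C2 by asymmetric Morita–Baylis–Hillman reaction; C7 from (R)-solketal and C9 by substrate-controlled alkoxyallylboration; C8/C17 by SmI2 Reformatsky lactonisation; C1/C10/C14 in the cycloaddition; C12 and C11 by substrate control; C6 by CBS reduction and inversion.

Key step: step 22

Remark: stereocentres that are destroyed later (CHBr in 24, the ozonide carbon in 28, C11 in 35–38, sulfur in 38, C6 in 44) are left undefined; the CBS antipode in step 34 is assigned on the assumption that the 2-substituted vinyl group acts as the larger ketone substituent.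

**Dienophile 10**

Step 1
Reactants: 1 pent-4-yn-1-ol
Product: 2 4-iodopent-4-en-1-ol
Conditions: NaI, Me3SiCl, H2O (0.5 equiv), MeCN, rt
Reagents that add atoms: sodium iodide [Na+].[I-]
Why: Markovnikov hydroiodination of the terminal alkyne by HI generated in situ gives the 2-iodo-1-alkene; no stereocentre is formed.

Step 2
Reactants: 2 4-iodopent-4-en-1-ol
Product: 3 4-iodopent-4-enal
Conditions: Dess–Martin periodinane, NaHCO3, CH2Cl2, 0 °C
Reagents that add atoms: none
Why: Dess–Martin oxidation of the primary alcohol stops at the aldehyde and leaves the alkenyl iodide untouched.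

Step 3
Reactants: 3 4-iodopent-4-enal; 4 1,1,1,3,3,3-hexafluoropropan-2-yl prop-2-enoate
Product: 5 hexafluoroisopropyl (3S)-3-hydroxy-6-iodo-2-methylidenehept-6-enoate
Conditions: α-isocupreine (cat.), DMF, −55 °C
Reagents that add atoms: none
Why: Asymmetric Morita–Baylis–Hillman reaction of the activated acrylate; the quinine-derived pseudoenantiomer of β-isocupreidine should give the 3S carbinol (C2) through its hydrogen-bonded betaine–aldehyde adduct.

Step 4
Reactants: 5 Morita–Baylis–Hillman adduct; 6 chloro(ethenyl)dimethylsilane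
Product: 7 vinyl(dimethyl)silyl ether of 5
Conditions: Et3N, DMAP (cat.), CH2Cl2, 0 °C
Reagents that add atoms: none
Why: O-silylation of the secondary allylic alcohol installs the silicon tether; C2 is not touched.

Step 5
Reactants: 7 vinylsilyl ether
Product: 8 hexafluoroisopropyl (5S)-5-(3-iodobut-3-en-1-yl)-2,2-dimethyl-2,5-dihydro-1,2-oxasilole-4-carboxylate
Conditions: Mo(=CHCMe2Ph)(=N-2,6-iPr2C6H3)[OCMe(CF3)2]2 (cat.), C6H6, 50 °C
Reagents that add atoms: none
Why: Silicon-tethered ring-closing metathesis between the vinylsilane and the 1,1-disubstituted acrylate alkene (ethene lost) closes the five-membered oxasilole, which locks silicon cis to C2 on the C14=C1 bond; the hindered 2-iodoalkene is a spectator.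

Step 6
Reactants: 8 oxasilole ester
Product: 9 [(5S)-5-(3-iodobut-3-en-1-yl)-2,2-dimethyl-2,5-dihydro-1,2-oxasilol-4-yl]methanol
Conditions: iBu2AlH (2.2 equiv), CH2Cl2, −78 °C
Reagents that add atoms: none
Why: Hydride reduction of the activated ester to the allylic alcohol (C15 at the alcohol level); Si–O and C–I bonds survive at low temperature.

Step 7
Reactants: 9 oxasilole methanol
Product: 10 (5S)-5-(3-iodobut-3-en-1-yl)-2,2-dimethyl-2,5-dihydro-1,2-oxasilole-4-carbaldehyde
Conditions: Dess–Martin periodinane, NaHCO3, CH2Cl2, 0 °C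
Reagents that add atoms: none
Why: Dess–Martin oxidation of the allylic alcohol gives the β-silyl enal in which C15 is the formyl carbon.

**Wittig reagent 14**

Step 8
Reactants: 11 1-(triphenyl-λ5-phosphanylidene)propan-2-one; 12 [(chloromethyl)sulfanyl]benzene
Product: 14 4-(phenylsulfanyl)-3-(triphenyl-λ5-phosphanylidene)butan-2-one, via phosphonium chloride 13 (not isolated)
Conditions: toluene, 80 °C; then aq NaOH, CH2Cl2
Reagents that add atoms: none
Why: C-alkylation of the keto-stabilised phosphorane by the reactive α-chloro sulfide and deprotonation of the phosphonium salt give the α-substituted Wittig reagent that carries C20.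

**Diene 31**

Step 9
Reactants: 15 3-(methoxymethoxy)prop-1-ene
Product: 16 2-[(2Z)-3-(methoxymethoxy)prop-2-en-1-yl]-4,4,5,5-tetramethyl-1,3,2-dioxaborolane
Conditions: sBuLi, THF, −78 °C; iPrOBpin; HCl/Et2O, −78 °C → rt
Reagents that add atoms: 2-isopropoxy-4,4,5,5-tetramethyl-1,3,2-dioxaborolane CC(C)OB1OC(C)(C)C(C)(C)O1
Why: Deprotonation of the allyl ether gives the oxygen-chelated Z-alkoxyallyllithium, which is borylated at the carbon remote from oxygen to give the Z-γ-alkoxyallylboronate.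

Step 10
Reactants: 17 [(4R)-2,2-dimethyl-1,3-dioxolan-4-yl]methanol
Product: 18 (4S)-2,2-dimethyl-1,3-dioxolane-4-carbaldehyde
Conditions: (COCl)2, DMSO, CH2Cl2, −78 °C; Et3N
Reagents that add atoms: none
Why: Swern oxidation gives the configurationally labile aldehyde without epimerisation when it is used crude (the descriptor changes only through CIP priorities).

Step 11
Reactants: 18 (4S)-2,2-dimethyl-1,3-dioxolane-4-carbaldehyde; 16 Z-γ-alkoxyallylboronate
Product: 19 (1R,2S)-1-[(4S)-2,2-dimethyl-1,3-dioxolan-4-yl]-2-(methoxymethoxy)but-3-en-1-ol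
Conditions: toluene, 4 Å MS, rt; aq NaHCO3 work-up
Reagents that add atoms: none
Why: Allylboration through a chair Zimmerman–Traxler transition state: the Z-alkoxy group gives the C8/C9 syn relation and Felkin addition anti to the dioxolane C–O bond gives the C7/C8 anti relation (L-arabino triad), so C9 is set S from the chiral-pool centre C7; C8 is oxidised next.

Step 12
Reactants: 19 homoallylic alcohol
Product: 20 (2S)-1-[(4S)-2,2-dimethyl-1,3-dioxolan-4-yl]-2-(methoxymethoxy)but-3-en-1-one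
Conditions: Dess–Martin periodinane, NaHCO3, CH2Cl2, 0 °C
Reagents that add atoms: none
Why: Buffered Dess–Martin oxidation gives the α,α′-dioxygenated ketone (C8) without epimerising C7 or C9.

Step 13
Reactants: 20 ketone
Product: 21 (2S,4S)-1,2-dihydroxy-4-(methoxymethoxy)hex-5-en-3-one
Conditions: AcOH/H2O 4:1, 40 °C
Reagents that add atoms: none
Why: Mild acid hydrolysis removes the terminal acetonide while the MOM ether survives.

Step 14
Reactants: 21 diol
Product: 22 (2S,4S)-1-[(tert-butyldiphenylsilyl)oxy]-2-hydroxy-4-(methoxymethoxy)hex-5-en-3-one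
Conditions: tBuPh2SiCl, imidazole, CH2Cl2, 0 °C
Reagents that add atoms: tert-butyl(chloro)diphenylsilane CC(C)(C)[Si](Cl)(c1ccccc1)c1ccccc1
Why: The bulky silyl chloride reacts only at the primary C6 hydroxyl.

Step 15
Reactants: 22 α-hydroxy ketone; 23 2-bromopropanoyl bromide
Product: 24 (2S,4S)-1-[(tert-butyldiphenylsilyl)oxy]-4-(methoxymethoxy)-3-oxohex-5-en-2-yl 2-bromopropanoate
Conditions: pyridine, CH2Cl2, −20 °C
Reagents that add atoms: none
Why: Acylation of the C7 hydroxyl places the C17–C19 unit on the oxygen that becomes the lactone oxygen, so the regiochemistry of lactonisation is fixed in advance.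

Step 16
Reactants: 24 bromo ester
Product: 25 (3R,4R,5S)-5-{[(tert-butyldiphenylsilyl)oxy]methyl}-4-hydroxy-4-[(1S)-1-(methoxymethoxy)prop-2-en-1-yl]-3-methyloxolan-2-one
Conditions: SmI2 (2.2 equiv), THF, −78 °C
Reagents that add atoms: none
Why: Intramolecular samarium Reformatsky reaction: the α-bromo ester is reduced faster than the ketone, and the samarium enolate adds to C8 through a chelated bicyclic transition state that keeps the bulky C9 side chain trans to both the C7 substituent and the C17 methyl, which sets C8 (R) and C17 (R) with OH, CH3 and C6 cis on the lactone.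

Step 17
Reactants: 25 MOM-protected lactone
Product: 26 (3R,4R,5S)-5-{[(tert-butyldiphenylsilyl)oxy]methyl}-4-hydroxy-4-[(1S)-1-hydroxyprop-2-en-1-yl]-3-methyloxolan-2-one
Conditions: Me2BBr, CH2Cl2, −78 °C; aq NaHCO3
Reagents that add atoms: none
Why: Bromoborane cleavage of the acetal-type MOM ether at low temperature frees the C9 hydroxyl and spares the silyl ether, the lactone and the alkene.

Step 18
Reactants: 26 diol lactone
Product: 27 (1S)-1-[(2S,3R,4R)-2-{[(tert-butyldiphenylsilyl)oxy]methyl}-3-hydroxy-4-methyl-5-oxooxolan-3-yl]prop-2-en-1-yl acetate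
Conditions: Ac2O, pyridine, DMAP (cat.), 0 °C
Reagents that add atoms: acetic anhydride CC(=O)OC(C)=O
Why: The secondary C9 hydroxyl is acetylated (final C9 acetate) while the hindered tertiary C8 hydroxyl does not react.

Step 19
Reactants: 27 allylic acetate
Product: 29 α-acetoxy aldehyde (C10 formyl), via ozonide 28 (not isolated)
Conditions: O3, CH2Cl2, −78 °C; then Me2S
Reagents that add atoms: ozone [O-][O+]=O
Why: Ozonolysis of the only alkene with reductive work-up gives the C10 aldehyde, which is used at once to avoid epimerisation at C9.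

Step 20
Reactants: 29 α-acetoxy aldehyde; 14 4-(phenylsulfanyl)-3-(triphenyl-λ5-phosphanylidene)butan-2-one
Product: 30 (1S,2Z)-1-[(2S,3R,4R)-2-{[(tert-butyldiphenylsilyl)oxy]methyl}-3-hydroxy-4-methyl-5-oxooxolan-3-yl]-4-oxo-3-[(phenylsulfanyl)methyl]pent-2-en-1-yl acetate
Conditions: toluene, 80 °C
Reagents that add atoms: none
Why: Wittig olefination with the keto-stabilised ylide gives the trisubstituted enone with C9 trans to the acetyl group (Z by CIP because of sulfur), so that C9 is cis to C20.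

Step 21
Reactants: 30 enone
Product: 31 2-silyloxy diene (C13=C12(OTBS)–C11(CH2SPh)=C10) with C8 OTBS
Conditions: tBuMe2SiOTf (3 equiv), Et3N, CH2Cl2, −78 → 0 °C
Reagents that add atoms: tert-butyldimethylsilyl trifluoromethanesulfonate CC(C)(C)[Si](C)(C)OS(=O)(=O)C(F)(F)F
Why: Kinetic enol silylation of the methyl ketone gives the cross-conjugated 2-silyloxy diene, and the tertiary C8 hydroxyl is silylated in the same operation; the alkene geometry is unchanged.

**Fragment union and completion**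

Step 22
Reactants: 10 oxasilole carbaldehyde; 31 2-silyloxy diene
Product: 32 Diels–Alder adduct (cyclohexene C1–C14–C13–C12–C11–C10 with 1-formyl and cis-fused oxasilole)
Conditions: Me2AlCl (1.5 equiv), CH2Cl2, −78 → −30 °C
Reagents that add atoms: none
Why: This is a Lewis-acid-promoted normal-demand [4+2] cycloaddition, concerted but asynchronous with the C13–C14 bond ahead of the C1–C10 bond; the closest known reaction type is the Diels–Alder reaction of 2-silyloxy dienes with α-substituted enals that forms a quaternary carbon, with a β-silyl enal serving as a β-hydroxy enal equivalent. The cyclohexene ring C1–C14–C13–C12–C11–C10 is closed by suprafacial [4π+2π] addition, and the para rule of the C12 silyloxy group together with the ortho rule of the C10 substituent pairs C13 with C14 and C10 with C1. C1 and C14 keep the ring-enforced cis relation of C2 and silicon, and the endo position of the formyl group places C15 cis to C9 at C10, which is the trans relation of C2 and C9 needed for the ten-membered ring. The step needs endo over exo selectivity, which is secured because the exo mode would push the SiMe2–O ring under the diene. It needs one face of each partner: the dienophile reacts anti to the C3 side chain on the five-membered ring, and the diene reacts anti to the fully substituted C8 (syn to the acetate) because allylic 1,3-strain with the CH2SPh group on C11 holds the C9–H bond in the diene plane. With both partners enantiopure these preferences are matched and should give the C1, C10 and C14 configuration of 47 (silicon in the place of O14).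

Step 23
Reactants: 32 Diels–Alder adduct
Product: 34 C15-methyl adduct, via tosylhydrazone 33 (not isolated)
Conditions: TsNHNH2, THF, 4 Å MS, rt; catecholborane, CHCl3, 0 °C; NaOAc·3H2O, 60 °C
Reagents that add atoms: 4-methylbenzenesulfonohydrazide Cc1ccc(cc1)S(=O)(=O)NN (present in 33 only)
Why: Tosylhydrazone formation at the only aldehyde and Kabalka-type reduction with catecholborane, followed by acetate-induced loss of sulfinate and N2 from the diazene, turn C15 into the methyl group without touching the silyl enol ether or the esters.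

Step 24
Reactants: 34 C15-methyl adduct
Product: 35 C12 ketone with free C2 hydroxyl and C14 fluorodimethylsilyl group
Conditions: HF·pyridine, pyridine, THF, 0 °C
Reagents that add atoms: hydrogen fluoride F
Why: HF cleaves the silyl enol ether to the C12 ketone (C11 epimers, inconsequential) and opens the strained Si–O bond of the oxasilole to a fluorosilane and the free C2 hydroxyl, which differentiates O2 from the latent O14; the tertiary TBS and primary TBDPS ethers react more slowly.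

Step 25
Reactants: 35 hydroxy ketone
Product: 36 C2 acetate
Conditions: Ac2O, DMAP, pyridine, CH2Cl2, rt
Reagents that add atoms: acetic anhydride CC(=O)OC(C)=O
Why: DMAP-catalysed acetylation of the only free hydroxyl installs the final C2 acetate.

Step 26
Reactants: 36 keto acetate
Product: 38 12α,14α-diol sulfoxide, via fluorosilyl 12α-alcohol 37 (not isolated)
Conditions: LiBH(sBu)3, THF, −78 °C; then KF, KHCO3, 30% H2O2, THF/MeOH, 0 °C → rt
Reagents that add atoms: hydrogen peroxide OO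
Why: The bulky borohydride attacks the C12 ketone along the equatorial trajectory because the axial approach on the α face is blocked by the syn-axial C14 silyl group, giving the axial 12α alcohol; the oxidative work-up is extended to a Tamao–Fleming oxidation that replaces silicon by hydroxyl with retention at C14 and also oxidises the sulfide to the sulfoxide.

Step 27
Reactants: 38 diol sulfoxide
Product: 39 12α,14α-diol with exocyclic C11=C20 alkene
Conditions: toluene, NaHCO3, 110 °C
Reagents that add atoms: none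
Why: Thermal syn elimination of the sulfoxide can only use the C11 hydrogen and gives the exocyclic methylene next to the C12 hydroxyl.

Step 28
Reactants: 39 allylic alcohol
Product: 40 11,20-epoxy 12α,14α-diol
Conditions: VO(acac)2 (cat.), tBuOOH, CH2Cl2, 0 °C → rt
Reagents that add atoms: tert-butyl hydroperoxide CC(C)(C)OO
Why: Hydroxyl-directed vanadium-catalysed epoxidation delivers oxygen to the alkene face syn to the allylic C12 hydroxyl, which sets C11 with the epoxide oxygen α; the electron-poor 2-iodoalkene has no directing group and is not attacked.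

Step 29
Reactants: 40 epoxy diol
Product: 41 12,14-bis(3-methylbutanoate)
Conditions: (iBuCO)2O, DMAP, Et3N, CH2Cl2, 40 °C
Reagents that add atoms: 3-methylbutanoic anhydride CC(C)CC(=O)OC(=O)CC(C)C
Why: DMAP-catalysed acylation esterifies both secondary hydroxyls with the final isovalerate groups; the C8 oxygen is still silylated.

Step 30
Reactants: 41 bis(isovalerate)
Product: 42 C6 primary alcohol with free C8 hydroxyl
Conditions: Bu4NF, AcOH, THF, rt
Reagents that add atoms: none
Why: Buffered fluoride removes the primary TBDPS and the tertiary TBS ethers without ester migration or epoxide opening.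

Step 31
Reactants: 42 diol
Product: 43 C6 aldehyde
Conditions: Dess–Martin periodinane, NaHCO3, CH2Cl2, 0 °C
Reagents that add atoms: none
Why: Dess–Martin oxidation converts the primary alcohol into the aldehyde while the tertiary C8 hydroxyl cannot be oxidised.

Step 32
Reactants: 43 iodo aldehyde
Product: 44 macrocyclic allylic alcohol (C6 epimers)
Conditions: CrCl2 (10 equiv), NiCl2 (cat.), DMSO/THF, rt, high dilution
Reagents that add atoms: none
Why: Intramolecular Nozaki–Hiyama–Kishi reaction: nickel-catalysed formation of the alkenylchromium species from the 2-iodoalkene and its addition to the C6 aldehyde close the ten-membered ring and create the exocyclic C5=C16 methylene; esters, epoxide and lactone are tolerated, and the C6 configuration formed here is erased in step 33.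

Step 33
Reactants: 44 macrocyclic allylic alcohol
Product: 45 macrocyclic C6 enone
Conditions: Dess–Martin periodinane, NaHCO3, CH2Cl2, 0 °C
Reagents that add atoms: none
Why: Dess–Martin oxidation of both allylic epimers converges on one enone.

Step 34
Reactants: 45 enone
Product: 46 (6R)-allylic alcohol
Conditions: (R)-2-methyl-CBS-oxazaborolidine (1 equiv), catecholborane, toluene, −78 °C
Reagents that add atoms: none
Why: Corey–Bakshi–Shibata reduction under reagent control: with the 2-substituted vinyl group as the larger substituent the R catalyst should deliver hydride to give the 6R alcohol, and 1,2-reduction at low temperature leaves esters and epoxide untouched.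

Step 35
Reactants: 46 (6R)-allylic alcohol
Product: 47 CNP0238609.2 (target)
Conditions: PPh3, Cl3CC(O)CCl3, CH2Cl2, −20 → 0 °C
Reagents that add atoms: hexachloroacetone ClC(Cl)(Cl)C(=O)C(Cl)(Cl)Cl
Why: Chlorination through the alkoxyphosphonium salt with SN2 displacement by chloride inverts C6 with little allylic transposition and converts the 6R alcohol into the 6S chloride; the tertiary C8 hydroxyl does not react.

**Compound list**

1 | pent-4-yn-1-ol | C#CCCCO | starting material
2 | 4-iodopent-4-en-1-ol | C=C(I)CCCO | intermediate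
3 | 4-iodopent-4-enal | C=C(I)CCC=O | intermediate
4 | 1,1,1,3,3,3-hexafluoropropan-2-yl prop-2-enoate | C=CC(=O)OC(C(F)(F)F)C(F)(F)F | starting material
5 | 1,1,1,3,3,3-hexafluoropropan-2-yl (3S)-3-hydroxy-6-iodo-2-methylidenehept-6-enoate | C=C(I)CC[C@H](O)C(=C)C(=O)OC(C(F)(F)F)C(F)(F)F | intermediate
6 | chloro(ethenyl)dimethylsilane | C=C[Si](C)(C)Cl | starting material
7 | 1,1,1,3,3,3-hexafluoropropan-2-yl (3S)-3-{[ethenyl(dimethyl)silyl]oxy}-6-iodo-2-methylidenehept-6-enoate | C=C(I)CC[C@H](O[Si](C)(C)C=C)C(=C)C(=O)OC(C(F)(F)F)C(F)(F)F | intermediate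
8 | 1,1,1,3,3,3-hexafluoropropan-2-yl (5S)-5-(3-iodobut-3-en-1-yl)-2,2-dimethyl-2,5-dihydro-1,2-oxasilole-4-carboxylate | C=C(I)CC[C@@H]1O[Si](C)(C)C=C1C(=O)OC(C(F)(F)F)C(F)(F)F | intermediate
9 | [(5S)-5-(3-iodobut-3-en-1-yl)-2,2-dimethyl-2,5-dihydro-1,2-oxasilol-4-yl]methanol | C=C(I)CC[C@@H]1O[Si](C)(C)C=C1CO | intermediate
10 | (5S)-5-(3-iodobut-3-en-1-yl)-2,2-dimethyl-2,5-dihydro-1,2-oxasilole-4-carbaldehyde | C=C(I)CC[C@@H]1O[Si](C)(C)C=C1C=O | intermediate
11 | 1-(triphenyl-λ5-phosphanylidene)propan-2-one | CC(=O)C=P(c1ccccc1)(c1ccccc1)c1ccccc1 | starting material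
12 | [(chloromethyl)sulfanyl]benzene | ClCSc1ccccc1 | starting material
13 | [3-oxo-1-(phenylsulfanyl)butan-2-yl]triphenylphosphonium chloride | CC(=O)C(CSc1ccccc1)[P+](c1ccccc1)(c1ccccc1)c1ccccc1.[Cl-] | intermediate
14 | 4-(phenylsulfanyl)-3-(triphenyl-λ5-phosphanylidene)butan-2-one | CC(=O)C(CSc1ccccc1)=P(c1ccccc1)(c1ccccc1)c1ccccc1 | intermediate
15 | 3-(methoxymethoxy)prop-1-ene | C=CCOCOC | starting material
16 | 2-[(2Z)-3-(methoxymethoxy)prop-2-en-1-yl]-4,4,5,5-tetramethyl-1,3,2-dioxaborolane | COCO/C=C\CB1OC(C)(C)C(C)(C)O1 | intermediate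
17 | [(4R)-2,2-dimethyl-1,3-dioxolan-4-yl]methanol | OC[C@@H]1COC(C)(C)O1 | starting material
18 | (4S)-2,2-dimethyl-1,3-dioxolane-4-carbaldehyde | O=C[C@@H]1COC(C)(C)O1 | intermediate
19 | (1R,2S)-1-[(4S)-2,2-dimethyl-1,3-dioxolan-4-yl]-2-(methoxymethoxy)but-3-en-1-ol | C=C[C@H](OCOC)[C@@H](O)[C@@H]1COC(C)(C)O1 | intermediate
20 | (2S)-1-[(4S)-2,2-dimethyl-1,3-dioxolan-4-yl]-2-(methoxymethoxy)but-3-en-1-one | C=C[C@H](OCOC)C(=O)[C@@H]1COC(C)(C)O1 | intermediate
21 | (2S,4S)-1,2-dihydroxy-4-(methoxymethoxy)hex-5-en-3-one | C=C[C@H](OCOC)C(=O)[C@@H](O)CO | intermediate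
22 | (2S,4S)-1-[(tert-butyldiphenylsilyl)oxy]-2-hydroxy-4-(methoxymethoxy)hex-5-en-3-one | C=C[C@H](OCOC)C(=O)[C@@H](O)CO[Si](c1ccccc1)(c1ccccc1)C(C)(C)C | intermediate
23 | 2-bromopropanoyl bromide (racemic) | CC(Br)C(Br)=O | starting material
24 | (2S,4S)-1-[(tert-butyldiphenylsilyl)oxy]-4-(methoxymethoxy)-3-oxohex-5-en-2-yl 2-bromopropanoate (both CHBr epimers) | C=C[C@H](OCOC)C(=O)[C@@H](OC(=O)C(C)Br)CO[Si](c1ccccc1)(c1ccccc1)C(C)(C)C | intermediate
25 | (3R,4R,5S)-5-{[(tert-butyldiphenylsilyl)oxy]methyl}-4-hydroxy-4-[(1S)-1-(methoxymethoxy)prop-2-en-1-yl]-3-methyloxolan-2-one | C=C[C@H](OCOC)[C@]1(O)[C@@H](C)C(=O)O[C@H]1CO[Si](c1ccccc1)(c1ccccc1)C(C)(C)C | intermediate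
26 | (3R,4R,5S)-5-{[(tert-butyldiphenylsilyl)oxy]methyl}-4-hydroxy-4-[(1S)-1-hydroxyprop-2-en-1-yl]-3-methyloxolan-2-one | C=C[C@H](O)[C@]1(O)[C@@H](C)C(=O)O[C@H]1CO[Si](c1ccccc1)(c1ccccc1)C(C)(C)C | intermediate
27 | (1S)-1-[(2S,3R,4R)-2-{[(tert-butyldiphenylsilyl)oxy]methyl}-3-hydroxy-4-methyl-5-oxooxolan-3-yl]prop-2-en-1-yl acetate | C=C[C@H](OC(C)=O)[C@]1(O)[C@@H](C)C(=O)O[C@H]1CO[Si](c1ccccc1)(c1ccccc1)C(C)(C)C | intermediate
28 | ozonide of 27 (3-substituted 1,2,4-trioxolane, ring carbon undefined) | C1OOC(O1)[C@H](OC(C)=O)[C@]2(O)[C@@H](C)C(=O)O[C@H]2CO[Si](c2ccccc2)(c2ccccc2)C(C)(C)C | intermediate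
29 | (1R)-1-[(2S,3S,4R)-2-{[(tert-butyldiphenylsilyl)oxy]methyl}-3-hydroxy-4-methyl-5-oxooxolan-3-yl]-2-oxoethyl acetate | O=C[C@H](OC(C)=O)[C@]1(O)[C@@H](C)C(=O)O[C@H]1CO[Si](c1ccccc1)(c1ccccc1)C(C)(C)C | intermediate
30 | (1S,2Z)-1-[(2S,3R,4R)-2-{[(tert-butyldiphenylsilyl)oxy]methyl}-3-hydroxy-4-methyl-5-oxooxolan-3-yl]-4-oxo-3-[(phenylsulfanyl)methyl]pent-2-en-1-yl acetate | CC(=O)/C(CSc1ccccc1)=C/[C@H](OC(C)=O)[C@]1(O)[C@@H](C)C(=O)O[C@H]1CO[Si](c1ccccc1)(c1ccccc1)C(C)(C)C | intermediate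
31 | (1S,2Z)-1-[(2S,3R,4R)-3-[(tert-butyldimethylsilyl)oxy]-2-{[(tert-butyldiphenylsilyl)oxy]methyl}-4-methyl-5-oxooxolan-3-yl]-4-[(tert-butyldimethylsilyl)oxy]-3-[(phenylsulfanyl)methyl]penta-2,4-dien-1-yl acetate | C=C(O[Si](C)(C)C(C)(C)C)/C(CSc1ccccc1)=C/[C@H](OC(C)=O)[C@]1(O[Si](C)(C)C(C)(C)C)[C@@H](C)C(=O)O[C@H]1CO[Si](c1ccccc1)(c1ccccc1)C(C)(C)C | intermediate
32 | Diels–Alder adduct: cyclohexene C1–C14–C13–C12–C11–C10 with C1 formyl (C15), C11=C12 TBS enol ether, C11 CH2SPh, C10 bearing the C9 acetoxy silyloxy-lactone side chain of 31, and the O2–SiMe2–C14 oxasilole cis-fused at C1–C14 with the 3-iodobut-3-enyl chain on C2; C1, C2, C7–C10, C14, C17 configured as in 47 (Si in the place of O14) | C=C(I)CC[C@@H]1O[Si](C)(C)[C@H]2CC(O[Si](C)(C)C(C)(C)C)=C(CSc3ccccc3)[C@H]([C@H](OC(C)=O)[C@]3(O[Si](C)(C)C(C)(C)C)[C@@H](C)C(=O)O[C@H]3CO[Si](c3ccccc3)(c3ccccc3)C(C)(C)C)[C@@]12C=O | intermediate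
33 | N-tosylhydrazone of 32 at C15 | C=C(I)CC[C@@H]1O[Si](C)(C)[C@H]2CC(O[Si](C)(C)C(C)(C)C)=C(CSc3ccccc3)[C@H]([C@H](OC(C)=O)[C@]3(O[Si](C)(C)C(C)(C)C)[C@@H](C)C(=O)O[C@H]3CO[Si](c3ccccc3)(c3ccccc3)C(C)(C)C)[C@@]12C=NNS(=O)(=O)c1ccc(C)cc1 | intermediate
34 | 32 with C15 as methyl (formyl reduced to CH3) | C=C(I)CC[C@@H]1O[Si](C)(C)[C@H]2CC(O[Si](C)(C)C(C)(C)C)=C(CSc3ccccc3)[C@H]([C@H](OC(C)=O)[C@]3(O[Si](C)(C)C(C)(C)C)[C@@H](C)C(=O)O[C@H]3CO[Si](c3ccccc3)(c3ccccc3)C(C)(C)C)[C@@]12C | intermediate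
35 | open-chain C2 alcohol: cyclohexanone (C12=O, C11 CH2SPh, C11 undefined) with C14α fluorodimethylsilyl, C1 methyl, free (2S) hydroxyl on the 5-iodohex-5-enyl chain; other centres as in 47 | C=C(I)CC[C@H](O)[C@@]1(C)[C@@H]([Si](C)(C)F)CC(=O)C(CSc2ccccc2)[C@@H]1[C@H](OC(C)=O)[C@]1(O[Si](C)(C)C(C)(C)C)[C@@H](C)C(=O)O[C@H]1CO[Si](c1ccccc1)(c1ccccc1)C(C)(C)C | intermediate
36 | C2 acetate of 35 | C=C(I)CC[C@H](OC(C)=O)[C@@]1(C)[C@@H]([Si](C)(C)F)CC(=O)C(CSc2ccccc2)[C@@H]1[C@H](OC(C)=O)[C@]1(O[Si](C)(C)C(C)(C)C)[C@@H](C)C(=O)O[C@H]1CO[Si](c1ccccc1)(c1ccccc1)C(C)(C)C | intermediate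
37 | 12α-alcohol of 36 (fluorosilane retained) | C=C(I)CC[C@H](OC(C)=O)[C@@]1(C)[C@@H]([Si](C)(C)F)C[C@@H](O)C(CSc2ccccc2)[C@@H]1[C@H](OC(C)=O)[C@]1(O[Si](C)(C)C(C)(C)C)[C@@H](C)C(=O)O[C@H]1CO[Si](c1ccccc1)(c1ccccc1)C(C)(C)C | intermediate
38 | 12α,14α-diol with C11 CH2S(O)Ph (sulfoxide; C11 and S undefined) | C=C(I)CC[C@H](OC(C)=O)[C@@]1(C)[C@@H](O)C[C@@H](O)C(CS(=O)c2ccccc2)[C@@H]1[C@H](OC(C)=O)[C@]1(O[Si](C)(C)C(C)(C)C)[C@@H](C)C(=O)O[C@H]1CO[Si](c1ccccc1)(c1ccccc1)C(C)(C)C | intermediate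
39 | 12α,14α-diol with exocyclic C11=C20 methylene | C=C(I)CC[C@H](OC(C)=O)[C@@]1(C)[C@@H](O)C[C@@H](O)C(=C)[C@@H]1[C@H](OC(C)=O)[C@]1(O[Si](C)(C)C(C)(C)C)[C@@H](C)C(=O)O[C@H]1CO[Si](c1ccccc1)(c1ccccc1)C(C)(C)C | intermediate
40 | (11R)-11,20-epoxide of 39 (epoxide oxygen α, syn to O12) | C=C(I)CC[C@H](OC(C)=O)[C@@]1(C)[C@@H](O)C[C@@H](O)[C@]2(CO2)[C@@H]1[C@H](OC(C)=O)[C@]1(O[Si](C)(C)C(C)(C)C)[C@@H](C)C(=O)O[C@H]1CO[Si](c1ccccc1)(c1ccccc1)C(C)(C)C | intermediate
41 | 12,14-bis(3-methylbutanoate) of 40 | C=C(I)CC[C@H](OC(C)=O)[C@@]1(C)[C@@H](OC(=O)CC(C)C)C[C@@H](OC(=O)CC(C)C)[C@]2(CO2)[C@@H]1[C@H](OC(C)=O)[C@]1(O[Si](C)(C)C(C)(C)C)[C@@H](C)C(=O)O[C@H]1CO[Si](c1ccccc1)(c1ccccc1)C(C)(C)C | intermediate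
42 | desilylated 41: C6 primary alcohol, free tertiary C8 hydroxyl | C=C(I)CC[C@H](OC(C)=O)[C@@]1(C)[C@@H](OC(=O)CC(C)C)C[C@@H](OC(=O)CC(C)C)[C@]2(CO2)[C@@H]1[C@H](OC(C)=O)[C@]1(O)[C@@H](C)C(=O)O[C@H]1CO | intermediate
43 | C6 aldehyde of 42 (seco-iodo aldehyde) | C=C(I)CC[C@H](OC(C)=O)[C@@]1(C)[C@@H](OC(=O)CC(C)C)C[C@@H](OC(=O)CC(C)C)[C@]2(CO2)[C@@H]1[C@H](OC(C)=O)[C@]1(O)[C@@H](C)C(=O)O[C@H]1C=O | intermediate
44 | 6-dechloro-6-hydroxy analogue of 47 (both C6 epimers) | C=C1CC[C@H](OC(C)=O)[C@@]2(C)[C@@H](OC(=O)CC(C)C)C[C@@H](OC(=O)CC(C)C)[C@]3(CO3)[C@@H]2[C@H](OC(C)=O)[C@]2(O)[C@@H](C)C(=O)O[C@H]2C1O | intermediate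
45 | 6-oxo analogue of 47 (macrocyclic enone, C5=C16 conjugated) | C=C1CC[C@H](OC(C)=O)[C@@]2(C)[C@@H](OC(=O)CC(C)C)C[C@@H](OC(=O)CC(C)C)[C@]3(CO3)[C@@H]2[C@H](OC(C)=O)[C@]2(O)[C@@H](C)C(=O)O[C@H]2C1=O | intermediate
46 | (6R)-6-dechloro-6-hydroxy analogue of 47 | C=C1CC[C@H](OC(C)=O)[C@@]2(C)[C@@H](OC(=O)CC(C)C)C[C@@H](OC(=O)CC(C)C)[C@]3(CO3)[C@@H]2[C@H](OC(C)=O)[C@]2(O)[C@@H](C)C(=O)O[C@H]2[C@@H]1O | intermediate
47 | CNP0238609.2, (1S,2S,6S,7R,8R,9S,10S,11R,12R,14S,17R)-2,9-diacetoxy-6-chloro-11,20-epoxy-8-hydroxy-12,14-bis(3-methylbutanoyloxy)briar-5(16)-en-19,7-olide | C=C1CC[C@H](OC(C)=O)[C@@]2(C)[C@@H](OC(=O)CC(C)C)C[C@@H](OC(=O)CC(C)C)[C@]3(CO3)[C@@H]2[C@H](OC(C)=O)[C@]2(O)[C@@H](C)C(=O)O[C@H]2[C@H]1Cl | target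

**Totals and risks**

Total step count: 35. Longest linear sequence: 26 steps (steps 10–35, from 17).

Step 22 (key step). What may go wrong: the bimolecular union at the congested C1–C10 bond may be slower than Lewis-acid-induced desilylation of the fully substituted diene. Fallback, setting out from 29 and 10 and coming back at 35: aldehyde 29 is condensed with the commercial ylide 11 to the C20-free E-enone F1, which is silylated (tBuMe2SiOTf, Et3N) to the less hindered diene F2 and combined with 10 under Me2AlCl to the C11-unsubstituted adduct F3. Hydrazone reduction as in step 23 gives the C15-methyl silyl enol ether F4. Its regiodefined enol ether is alkylated at C11 with 12 and ZnBr2 (cat.) to the α-(phenylsulfanylmethyl) ketone F5, and HF·pyridine then opens the oxasilole to give 35. The price is the loss of the allylic-strain element, so the diene face would then rest only on the anti position of the bulky C8 group.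

Step 32. What may go wrong: slow closure of the ten-membered ring, with competing reduction of the alkenyl iodide or oligomerisation. Fallback, setting out from 42 and coming back at 45: 42 is oxidised (TEMPO, PhI(OAc)2, aq MeCN) to the C6 carboxylic acid F6 and converted (PhSH, DCC, DMAP) into the S-phenyl thioester F7. The iodide is exchanged (Me3SnSnMe3, Pd(PPh3)4, toluene, 80 °C) to give the alkenylstannane thioester F8. A Liebeskind–Srogl type macrocyclic acylation (Pd2(dba)3, tri(2-furyl)phosphine, CuO2PPh2, THF, high dilution) then gives enone 45 directly, so that the ring is closed by acyl coupling and not by carbonyl addition.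

Step 26. What may go wrong: poor facial selectivity in the hydride addition to the C12 ketone. Fallback, setting out from 39 (as a C12 epimer mixture) and coming back at 39: the allylic C12 hydroxyl is oxidised selectively with MnO2 to the β-hydroxy enone F9, which is reduced under Narasaka–Prasad conditions (Et2BOMe, NaBH4, THF/MeOH, −78 °C). The boron chelate of the C14 hydroxyl directs external hydride to give the syn-1,3-diol 39, replacing steric control by chelation control.

Further compounds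
F1 | step 22 | (1S,2E)-1-[(2S,3R,4R)-2-{[(tert-butyldiphenylsilyl)oxy]methyl}-3-hydroxy-4-methyl-5-oxooxolan-3-yl]-4-oxopent-2-en-1-yl acetate | CC(=O)/C=C/[C@H](OC(C)=O)[C@]1(O)[C@@H](C)C(=O)O[C@H]1CO[Si](c1ccccc1)(c1ccccc1)C(C)(C)C
F2 | step 22 | C20-free 2-silyloxy diene (analogue of 31 without CH2SPh, C8 OTBS) | C=C(O[Si](C)(C)C(C)(C)C)/C=C/[C@H](OC(C)=O)[C@]1(O[Si](C)(C)C(C)(C)C)[C@@H](C)C(=O)O[C@H]1CO[Si](c1ccccc1)(c1ccccc1)C(C)(C)C
F3 | step 22 | Diels–Alder adduct lacking the C11 substituent (analogue of 32 with C11–H) | C=C(I)CC[C@@H]1O[Si](C)(C)[C@H]2CC(O[Si](C)(C)C(C)(C)C)=C[C@H]([C@H](OC(C)=O)[C@]3(O[Si](C)(C)C(C)(C)C)[C@@H](C)C(=O)O[C@H]3CO[Si](c3ccccc3)(c3ccccc3)C(C)(C)C)[C@@]12C=O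
F4 | step 22 | C15-methyl analogue of F3 | C=C(I)CC[C@@H]1O[Si](C)(C)[C@H]2CC(O[Si](C)(C)C(C)(C)C)=C[C@H]([C@H](OC(C)=O)[C@]3(O[Si](C)(C)C(C)(C)C)[C@@H](C)C(=O)O[C@H]3CO[Si](c3ccccc3)(c3ccccc3)C(C)(C)C)[C@@]12C
F5 | step 22 | C12 ketone with C11 CH2SPh and intact oxasilole (C11 undefined) | C=C(I)CC[C@@H]1O[Si](C)(C)[C@H]2CC(=O)C(CSc3ccccc3)[C@H]([C@H](OC(C)=O)[C@]3(O[Si](C)(C)C(C)(C)C)[C@@H](C)C(=O)O[C@H]3CO[Si](c3ccccc3)(c3ccccc3)C(C)(C)C)[C@@]12C
F6 | step 32 | C6 carboxylic acid from 42 | C=C(I)CC[C@H](OC(C)=O)[C@@]1(C)[C@@H](OC(=O)CC(C)C)C[C@@H](OC(=O)CC(C)C)[C@]2(CO2)[C@@H]1[C@H](OC(C)=O)[C@]1(O)[C@@H](C)C(=O)O[C@H]1C(=O)O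
F7 | step 32 | S-phenyl C6 thioester of F6 | C=C(I)CC[C@H](OC(C)=O)[C@@]1(C)[C@@H](OC(=O)CC(C)C)C[C@@H](OC(=O)CC(C)C)[C@]2(CO2)[C@@H]1[C@H](OC(C)=O)[C@]1(O)[C@@H](C)C(=O)O[C@H]1C(=O)Sc1ccccc1
F8 | step 32 | C5 trimethylstannyl analogue of F7 | C=C([Sn](C)(C)C)CC[C@H](OC(C)=O)[C@@]1(C)[C@@H](OC(=O)CC(C)C)C[C@@H](OC(=O)CC(C)C)[C@]2(CO2)[C@@H]1[C@H](OC(C)=O)[C@]1(O)[C@@H](C)C(=O)O[C@H]1C(=O)Sc1ccccc1
F9 | step 26 | 14α-hydroxy C12 enone (C11=C20 conjugated) from 39 | C=C(I)CC[C@H](OC(C)=O)[C@@]1(C)[C@@H](O)CC(=O)C(=C)[C@@H]1[C@H](OC(C)=O)[C@]1(O[Si](C)(C)C(C)(C)C)[C@@H](C)C(=O)O[C@H]1CO[Si](c1ccccc1)(c1ccccc1)C(C)(C)C
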